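**Retrosynthetic overview**

1. The target is a 5,6,7-trihydroxyisochroman-1-one: lactone ring C1(=O)–O2–C3–C4–C4a–C8a fused to the benzene ring, CO2H on C3 and, cis to it on C4, the arm C2'(CO2H)–C3'H2–CO2H. That arm is a succinic acid, i.e. a C4 vinyl group plus two CO. The bonds from C2' and C3' to their carboxyl carbons are therefore made last, by palladium-catalysed oxidative dicarbonylation of the 4-vinyl lactone 12 with CO and benzyl alcohol (→ 15); one hydrogenolysis of six benzyl groups then gives 16.
2. The lactone ring is the only ring formed; the benzene ring is bought as the tribenzyl ether of gallic acid. The ring is closed by transesterification of the C3 hydroxyl of hydroxy ester 11 onto the ortho benzyl benzoate, which turns the anti C3–OH/C4–aryl pair into the 3,4-cis lactone.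
3. The C3–C4 bond and both ring stereocentres come from a chiral-phosphoric-acid-catalysed allylboration of benzyl glyoxylate 9 with the (E)-γ-aryl allylboronate 7 (chair transition state, E → anti).
4. Boronate 7 comes from 3,4,5-tris(benzyloxy)benzoic acid 1 by benzyl esterification, bromination at C2, Suzuki–Miyaura coupling with the (E)-3-hydroxypropenyl boronate 5 and palladium-catalysed exchange of OH for Bpin. Every protecting group is benzyl, so the alcohol expelled on lactonisation cannot scramble esters and one final step deprotects everything.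

Key step: step 8

Assumption (remark on the chemistry): 3,4,5-tris(benzyloxy)benzoic acid 1, the tribenzyl ether of gallic acid, is taken as a purchased starting material.

Assumption (remark on the chemistry): the antipodes written for the two chiral controllers, (S)-TRIP in step 6 and the (S,S)-bis(oxazoline) in step 8, are taken to be the ones that give the drawn configuration; if a test run shows the opposite sense, the other antipode is used and nothing else changes.

**Route**

Step 1
Reactants: 1 3,4,5-tris(benzyloxy)benzoic acid; 2 benzyl bromide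
Product: 3 benzyl 3,4,5-tris(benzyloxy)benzoate
Conditions: BnBr (1.1 equiv), K2CO3 (1.5 equiv), DMF, rt to 40 °C
Reagents that add atoms: none
Why: SN2 O-alkylation of the potassium carboxylate by benzyl bromide (ester formation under Williamson-type conditions) should be clean, since the carboxylic acid is the only acidic site and the three benzyl ethers are inert to carbonate in DMF.

Step 2
Reactants: 3 benzyl 3,4,5-tris(benzyloxy)benzoate
Product: 4 benzyl 2-bromo-3,4,5-tris(benzyloxy)benzoate
Conditions: NBS (1.05 equiv), MeCN, 0 °C to rt, dark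
Reagents that add atoms: N-bromosuccinimide, O=C1CCC(=O)N1Br
Why: Electrophilic aromatic bromination should go to C2 (equivalent to C6), the only free position on the ring that carries three alkoxy donors (ortho to the 3-OBn, para to the 5-OBn), while the phenyl rings of the benzyl groups are far less activated and one equivalent of reagent limits dibromination.

Step 3
Reactants: 4 benzyl 2-bromo-3,4,5-tris(benzyloxy)benzoate; 5 (E)-3-(4,4,5,5-tetramethyl-1,3,2-dioxaborolan-2-yl)prop-2-en-1-ol
Product: 6 benzyl 3,4,5-tris(benzyloxy)-2-[(E)-3-hydroxyprop-1-en-1-yl]benzoate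
Conditions: Pd(OAc)2 (3 mol %), SPhos (6 mol %), K3PO4 (3 equiv), toluene/H2O, 70 °C
Reagents that add atoms: none
Why: Suzuki–Miyaura coupling, in which the bulky electron-rich biarylphosphine lets zerovalent palladium insert into the di-ortho-substituted aryl bromide, the alkenyl group is transferred with retention of its E geometry, and the benzyl ester and free allylic alcohol should tolerate the phosphate base.

Step 4
Reactants: 6 benzyl 3,4,5-tris(benzyloxy)-2-[(E)-3-hydroxyprop-1-en-1-yl]benzoate
Product: 7 benzyl 3,4,5-tris(benzyloxy)-2-[(E)-3-(4,4,5,5-tetramethyl-1,3,2-dioxaborolan-2-yl)prop-1-en-1-yl]benzoate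
Conditions: B2pin2 (1.3 equiv), [Pd(MeCN)4](BF4)2 (5 mol %), DMSO/MeOH, 40 °C
Reagents that add atoms: bis(pinacolato)diboron, CC1(C)OB(OC1(C)C)B1OC(C)(C)C(C)(C)O1
Why: Palladium-catalysed borylation of an allylic alcohol, in which the diboron reagent activates the hydroxyl as a borate leaving group, ionisation gives an η3-allylpalladium intermediate, and boryl transfer to the unhindered CH2 terminus should give the linear boronate with the E alkene kept in conjugation with the arene.

Step 5
Reactants: 8 dibenzyl L-tartrate
Product: 9 benzyl glyoxylate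
Conditions: H5IO6 (1.1 equiv), Et2O, 0 °C to rt; vacuum distillation to the dry monomer
Reagents that add atoms: none
Why: Malaprade glycol cleavage through a cyclic periodate ester should split the symmetrical 1,2-diol into two molecules of the glyoxylate without touching the benzyl esters.

Step 6
Reactants: 7 benzyl 3,4,5-tris(benzyloxy)-2-[(E)-3-(4,4,5,5-tetramethyl-1,3,2-dioxaborolan-2-yl)prop-1-en-1-yl]benzoate; 9 benzyl glyoxylate
Product: 11 benzyl (2S,3R)-3-[2,3,4-tris(benzyloxy)-6-(benzyloxycarbonyl)phenyl]-2-hydroxypent-4-enoate, via O-pinacolboryl ether 10 (not isolated)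
Conditions: 9 (1.5 equiv), (S)-TRIP [(S)-3,3'-bis(2,4,6-triisopropylphenyl)-1,1'-binaphthyl-2,2'-diyl hydrogen phosphate] (5 mol %), 4 Å MS, toluene, −40 °C; aq. NaHCO3 work-up
Reagents that add atoms: none
Why: Chiral-phosphoric-acid-catalysed allylboration through a closed six-membered chair (Zimmerman–Traxler) transition state, in which the E geometry of 7 places the aryl group equatorial and so fixes the anti relation of C2–OH and C3–aryl, while the (S)-acid, hydrogen-bonded to the pseudoaxial boronate oxygen and the formyl hydrogen, should direct the allyl γ-carbon to the Si face of 9 (by analogy with the Re-face delivery that the (R)-acid gives with aromatic aldehydes) and thereby set (2S,3R); aqueous work-up hydrolyses borate 10.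

Step 7
Reactants: 11 benzyl (2S,3R)-3-[2,3,4-tris(benzyloxy)-6-(benzyloxycarbonyl)phenyl]-2-hydroxypent-4-enoate
Product: 12 benzyl (3S,4R)-5,6,7-tris(benzyloxy)-1-oxo-4-vinylisochromane-3-carboxylate (3,4-cis)
Conditions: TsOH·H2O (10 mol %), toluene, 80 °C
Reagents that add atoms: none
Why: Acid-catalysed intramolecular transesterification (6-exo-trig acyl substitution) of the C2 hydroxyl on the ortho benzyl benzoate, in which no bond to either stereocentre is broken so that the anti hydroxy ester should become the 3,4-cis lactone, and in which the expelled benzyl alcohol cannot scramble the benzyl ester on C3.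

Step 8
Reactants: 12 benzyl (3S,4R)-5,6,7-tris(benzyloxy)-1-oxo-4-vinylisochromane-3-carboxylate; 13 benzyl alcohol; 14 carbon monoxide
Product: 15 dibenzyl (2R)-2-[(3S,4R)-5,6,7-tris(benzyloxy)-3-(benzyloxycarbonyl)-1-oxoisochroman-4-yl]butanedioate
Conditions: Pd(OCOCF3)2 (5 mol %), 2,2'-(propane-2,2-diyl)bis[(4S)-4-phenyl-4,5-dihydro-1,3-oxazole] (6 mol %), p-benzoquinone (1.5 equiv), TsOH·H2O (2 mol %), CO (5 bar), BnOH (10 equiv), THF, 20 °C
Reagents that add atoms: benzyl alcohol (second molecule), OCc1ccccc1; carbon monoxide (second molecule), [C-]#[O+]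
Why: Divalent palladium bound to the chiral bis(oxazoline) is converted by CO and benzyl alcohol into a benzyloxycarbonyl–palladium species that adds syn across the vinyl group with the ester carbon on terminal C3' and palladium on C2'; a second CO then inserts into the C2'–Pd bond with retention, a second benzyl alcohol cleaves the acyl to the second ester, and p-benzoquinone returns zerovalent palladium to the divalent state. The closest known reaction is the oxidative bis(alkoxycarbonylation) of terminal alkenes to 2-substituted succinates with palladium and benzoquinone, including its ligand-controlled asymmetric variants. No ring is closed; the two new skeletal bonds are C2'–CO2Bn and C3'–CO2Bn, each built from one CO and one benzyl alcohol. The new centre C2' is set in the migratory insertion by the alkene face that palladium binds, which the chiral ligand should control; the C4 centre modulates it, because the vinyl group sits pseudoaxial on the half-chair lactone (away from the peri C5 benzyloxy group) between the arene and the cis C3 ester, so the ligand antipode matched to this bias is the one used. The step needs the palladium on the internal carbon, which a monosubstituted unconjugated alkene favours, and it needs CO insertion to outrun β-hydride elimination toward C4 (which would give the unsaturated monoester or move the alkene into conjugation with the arene and erase C4), which CO pressure, room temperature and the hydride-scavenging quinone should secure. The lactone, benzyl esters and benzyl ethers should be inert under these nearly neutral conditions, and any exchange of ester groups with the benzyl alcohol is degenerate.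

Step 9
Reactants: 15 dibenzyl (2R)-2-[(3S,4R)-5,6,7-tris(benzyloxy)-3-(benzyloxycarbonyl)-1-oxoisochroman-4-yl]butanedioate
Product: 16 (2R)-2-[(3S,4R)-3-carboxy-5,6,7-trihydroxy-1-oxoisochroman-4-yl]butanedioic acid (target)
Conditions: H2 (1 atm), 10% Pd/C, THF/MeOH, rt; filtration under argon
Reagents that add atoms: none
Why: Heterogeneous hydrogenolysis should cleave the three benzyl aryl ethers and three benzyl esters at their benzylic C–O bonds, whereas the lactone C–O bonds are not benzylic and the C3, C4 and C2' centres carry no cleavable bond, so the configuration set earlier should be kept.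

**Compound list**

1 | 3,4,5-tris(benzyloxy)benzoic acid | O=C(O)c1cc(OCc2ccccc2)c(OCc2ccccc2)c(OCc2ccccc2)c1 | starting material
2 | benzyl bromide | BrCc1ccccc1 | starting material
3 | benzyl 3,4,5-tris(benzyloxy)benzoate | O=C(OCc1ccccc1)c1cc(OCc2ccccc2)c(OCc2ccccc2)c(OCc2ccccc2)c1 | intermediate
4 | benzyl 2-bromo-3,4,5-tris(benzyloxy)benzoate | O=C(OCc1ccccc1)c1cc(OCc2ccccc2)c(OCc2ccccc2)c(OCc2ccccc2)c1Br | intermediate
5 | (E)-3-(4,4,5,5-tetramethyl-1,3,2-dioxaborolan-2-yl)prop-2-en-1-ol | OC/C=C/B1OC(C)(C)C(C)(C)O1 | starting material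
6 | benzyl 3,4,5-tris(benzyloxy)-2-[(E)-3-hydroxyprop-1-en-1-yl]benzoate | O=C(OCc1ccccc1)c1cc(OCc2ccccc2)c(OCc2ccccc2)c(OCc2ccccc2)c1/C=C/CO | intermediate
7 | benzyl 3,4,5-tris(benzyloxy)-2-[(E)-3-(4,4,5,5-tetramethyl-1,3,2-dioxaborolan-2-yl)prop-1-en-1-yl]benzoate | O=C(OCc1ccccc1)c1cc(OCc2ccccc2)c(OCc2ccccc2)c(OCc2ccccc2)c1/C=C/CB3OC(C)(C)C(C)(C)O3 | intermediate
8 | dibenzyl L-tartrate, (2R,3R) | O=C(OCc1ccccc1)[C@H](O)[C@@H](O)C(=O)OCc1ccccc1 | starting material
9 | benzyl glyoxylate | O=CC(=O)OCc1ccccc1 | intermediate
10 | O-pinacolboryl ether of 11 (not isolated) | C=C[C@H](c1c(C(=O)OCc2ccccc2)cc(OCc2ccccc2)c(OCc2ccccc2)c1OCc3ccccc3)[C@H](OB4OC(C)(C)C(C)(C)O4)C(=O)OCc5ccccc5 | intermediate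
11 | benzyl (2S,3R)-3-[2,3,4-tris(benzyloxy)-6-(benzyloxycarbonyl)phenyl]-2-hydroxypent-4-enoate (anti) | C=C[C@H](c1c(C(=O)OCc2ccccc2)cc(OCc2ccccc2)c(OCc2ccccc2)c1OCc3ccccc3)[C@H](O)C(=O)OCc4ccccc4 | intermediate
12 | benzyl (3S,4R)-5,6,7-tris(benzyloxy)-1-oxo-4-vinylisochromane-3-carboxylate (3,4-cis) | C=C[C@@H]1c2c(cc(OCc3ccccc3)c(OCc3ccccc3)c2OCc3ccccc3)C(=O)O[C@@H]1C(=O)OCc4ccccc4 | intermediate
13 | benzyl alcohol | OCc1ccccc1 | starting material
14 | carbon monoxide | [C-]#[O+] | starting material
15 | dibenzyl (2R)-2-[(3S,4R)-5,6,7-tris(benzyloxy)-3-(benzyloxycarbonyl)-1-oxoisochroman-4-yl]butanedioate | O=C(OCc5ccccc5)C[C@@H](C(=O)OCc5ccccc5)[C@@H]1c2c(cc(OCc3ccccc3)c(OCc3ccccc3)c2OCc3ccccc3)C(=O)O[C@@H]1C(=O)OCc4ccccc4 | intermediate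
16 | (2R)-2-[(3S,4R)-3-carboxy-5,6,7-trihydroxy-1-oxoisochroman-4-yl]butanedioic acid | O=C(O)C[C@@H](C(=O)O)[C@@H]1c2c(cc(O)c(O)c2O)C(=O)O[C@@H]1C(=O)O | target

**Step count**

Total: 9 steps. Longest linear sequence: 8 steps (1, 2, 3, 4, 6, 7, 8, 9 from 3,4,5-tris(benzyloxy)benzoic acid); step 5 is a one-step side branch.

**Steps most likely to fail**

1. Step 8. The two faces of the vinyl group may be poorly distinguished if the ligand and the C4 centre are mismatched or the ligand's influence is weak. β-Hydride elimination from the C2' alkylpalladium may also compete, moving the alkene toward the arene or giving the unsaturated monoester. The fallback sets out from 12 and returns at 16. Cross-metathesis of 12 with benzyl acrylate (second-generation Hoveyda–Grubbs catalyst, CH2Cl2, 40 °C) should give benzyl (3S,4R)-5,6,7-tris(benzyloxy)-4-[(E)-3-(benzyloxy)-3-oxoprop-1-en-1-yl]-1-oxoisochromane-3-carboxylate F1. Rhodium-catalysed asymmetric 1,4-addition of potassium vinyltrifluoroborate ([RhCl(C2H4)2]2, chiral bicyclic diene ligand, aqueous dioxane, no strong base) would then place a vinyl group on C2' under ligand control and give benzyl (3S,4R)-5,6,7-tris(benzyloxy)-4-[(3S)-1-(benzyloxy)-1-oxopent-4-en-3-yl]-1-oxoisochromane-3-carboxylate F2. Lemieux–Johnson cleavage (OsO4 cat., NaIO4, 2,6-lutidine, dioxane/H2O) would give benzyl (3S,4R)-5,6,7-tris(benzyloxy)-4-[(2R)-4-(benzyloxy)-1,4-dioxobutan-2-yl]-1-oxoisochromane-3-carboxylate F3. Pinnick oxidation (NaClO2, NaH2PO4, 2-methylbut-2-ene, t-BuOH/H2O) would give (2R)-4-(benzyloxy)-2-[(3S,4R)-5,6,7-tris(benzyloxy)-3-(benzyloxycarbonyl)-1-oxoisochroman-4-yl]-4-oxobutanoic acid F4. Hydrogenolysis of F4 under the conditions of step 9 gives 16.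

2. Step 6. The uncatalysed addition to the very electrophilic glyoxylate may erode the enantioface selection, and C–C bond formation may be slow at a γ-carbon flanked by a 2,6-disubstituted aryl group. The fallback sets out from 6 and returns at 11, replacing catalyst control by reagent control. Palladium-catalysed borylation of 6 with tetrahydroxydiboron (B2(OH)4, [Pd(MeCN)4](BF4)2, DMSO/MeOH) should give (E)-3-[2,3,4-tris(benzyloxy)-6-(benzyloxycarbonyl)phenyl]prop-2-en-1-ylboronic acid F5. Esterification with diisopropyl L-tartrate (MgSO4, Et2O) would give the diisopropyl (R,R)-tartrate allylboronate F6. F6 is added to 9 in toluene over 4 Å MS at −78 °C through the same chair, so the product is still anti, and the (R,R)-tartrate is the antipode expected to favour Si-face attack and give 11 after aqueous work-up.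

3. Step 4. The boryl group may be lost by protodeboronation in the protic medium, or ionisation of the hindered allylic alcohol may stall. The fallback sets out from 4 and returns at 7, avoiding the allylpalladium intermediate. Heck coupling of 4 with vinylboronic acid pinacol ester under anhydrous conditions (Pd(OAc)2, P(t-Bu)3, Et3N, toluene, 90 °C; the boryl group is retained without aqueous base) should give benzyl 3,4,5-tris(benzyloxy)-2-[(E)-2-(4,4,5,5-tetramethyl-1,3,2-dioxaborolan-2-yl)ethenyl]benzoate F7. Matteson homologation with chloromethyllithium made in the flask in the presence of F7 (ICH2Cl, n-BuLi, THF, −78 °C to rt; boron ate-complex formation should outrun addition to the hindered benzoate) would insert CH2 into the C–B bond with retention of the E geometry and give 7.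

**Further compounds**

F1 | step 8 | benzyl (3S,4R)-5,6,7-tris(benzyloxy)-4-[(E)-3-(benzyloxy)-3-oxoprop-1-en-1-yl]-1-oxoisochromane-3-carboxylate | O=C(OCc5ccccc5)/C=C/[C@@H]1c2c(cc(OCc3ccccc3)c(OCc3ccccc3)c2OCc3ccccc3)C(=O)O[C@@H]1C(=O)OCc4ccccc4
F2 | step 8 | benzyl (3S,4R)-5,6,7-tris(benzyloxy)-4-[(3S)-1-(benzyloxy)-1-oxopent-4-en-3-yl]-1-oxoisochromane-3-carboxylate | O=C(OCc5ccccc5)C[C@@H](C=C)[C@@H]1c2c(cc(OCc3ccccc3)c(OCc3ccccc3)c2OCc3ccccc3)C(=O)O[C@@H]1C(=O)OCc4ccccc4
F3 | step 8 | benzyl (3S,4R)-5,6,7-tris(benzyloxy)-4-[(2R)-4-(benzyloxy)-1,4-dioxobutan-2-yl]-1-oxoisochromane-3-carboxylate | O=C(OCc5ccccc5)C[C@@H](C=O)[C@@H]1c2c(cc(OCc3ccccc3)c(OCc3ccccc3)c2OCc3ccccc3)C(=O)O[C@@H]1C(=O)OCc4ccccc4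
F4 | step 8 | (2R)-4-(benzyloxy)-2-[(3S,4R)-5,6,7-tris(benzyloxy)-3-(benzyloxycarbonyl)-1-oxoisochroman-4-yl]-4-oxobutanoic acid | O=C(OCc5ccccc5)C[C@@H](C(=O)O)[C@@H]1c2c(cc(OCc3ccccc3)c(OCc3ccccc3)c2OCc3ccccc3)C(=O)O[C@@H]1C(=O)OCc4ccccc4
F5 | step 6 | (E)-3-[2,3,4-tris(benzyloxy)-6-(benzyloxycarbonyl)phenyl]prop-2-en-1-ylboronic acid | O=C(OCc1ccccc1)c1cc(OCc2ccccc2)c(OCc2ccccc2)c(OCc2ccccc2)c1/C=C/CB(O)O
F6 | step 6 | diisopropyl (4R,5R)-2-{(E)-3-[2,3,4-tris(benzyloxy)-6-(benzyloxycarbonyl)phenyl]prop-2-en-1-yl}-1,3,2-dioxaborolane-4,5-dicarboxylate | O=C(OCc1ccccc1)c1cc(OCc2ccccc2)c(OCc2ccccc2)c(OCc2ccccc2)c1/C=C/CB3O[C@@H](C(=O)OC(C)C)[C@H](C(=O)OC(C)C)O3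
F7 | step 4 | benzyl 3,4,5-tris(benzyloxy)-2-[(E)-2-(4,4,5,5-tetramethyl-1,3,2-dioxaborolan-2-yl)ethenyl]benzoate | O=C(OCc1ccccc1)c1cc(OCc2ccccc2)c(OCc2ccccc2)c(OCc2ccccc2)c1/C=C/B3OC(C)(C)C(C)(C)O3
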